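The ratio I begin with is the share of E turned into L at 27 min in the dusk run over the same share in the autumn run, 1.00, although the dusk run is charged with 1.67 times the E, so I take up the bench rule for a pseudo-first-order flask: one constant k, read at 5.4 min, with E falling exponentially.

| flask | E | X | time |
|---|---|---|---|
| dusk | 0.0500 M | 0.00400 M |  |
| autumn | 0.0300 M | 0.00400 M |  |
| dawn | 0.0500 M | 0.0120 M |  |
| winter | 0.0500 M | 0.00400 M | 81 min |

| dusk run: time / min | dusk run: [L] / M | autumn run: time / min | autumn run: [L] / M | dawn run: time / min | dawn run: [L] / M |
|---|---|---|---|---|---|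
| 1.1 | 0.00109 | 1.1 | 9.6 × 10⁻⁴ | 1.1 | 0.00341 |
| 2.4 | 0.00313 | 2.4 | 0.00180 | 2.4 | 0.00685 |
| 5.4 | 0.00713 | 5.4 | 0.00416 | 5.4 | 0.01401 |
| 12 | 0.01389 | 12 | 0.00857 | 12 | 0.02529 |
| 27 | 0.02366 | 27 | 0.01420 | 27 | 0.03547 |

(readings scatter by 2 × 10⁻⁴ M)

1. how the opening rate goes with [E] round the charge of the dusk run: the exponent of the rate at two percent of E gone to L (one fixed amount of L, the same in the runs compared)
2. how the opening rate goes with [X] round the charge of the dusk run: the exponent of the rate at two percent of E gone to L
3. L in the winter run at 81 min, as a share of the E charged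

- Overall: E -> L, with X as catalyst.
- Constant volume, constant temperature.
- Readings of a species count what is bound in complexes too.
- An order is taken over about fifteen percent of the charge, up and down.

k = ln[c(E) charged / (c(E) charged − c(L))] / t

dusk: 0.0285 min⁻¹; autumn: 0.0276 min⁻¹; dawn: 0.0609 min⁻¹

From these I reckon an order of 1.06 in E and 0.691 in X. But at 27 min the rule asks 0.02683 M of the dusk run, which reads 0.02366 M, and that gap of 0.003172 M is 15.9 times the scatter, so the rule stops working there. I keep it as the large term and compute only the correction, taking the gap as a slow first-order leak of L and naming the leak constant, the L lost per minute for each unit of L present: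

mean c(L) in the dusk run, by trapezia through the readings: 0.01371 M

leak constant = gap / (mean c(L) · t) = 0.00857 min⁻¹

The dawn run, whose k is twice that of the dusk run, gives 0.00781 min⁻¹ by the same reckoning, so I carry the dusk value to the winter run, which has the dusk charge:

share of L at 81 min = k/(k − leak) · [exp(−leak·t) − exp(−k·t)] = 57.2%

The thing to watch is c(L) turning over, which my reckoning puts near 60.3 min.

The forecast stands at 1, 0.7 and 75%, higher than my share, and reads the sag in k thus: “That suggests catalyst loss”.

The flask gives 0.90, 0.80 and 56.0%.

    X + E ⇌ XE, settled at all times (5.070 L mol⁻¹)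
    XE → L + X (2.280 min⁻¹)
    L → Qa (0.009240 min⁻¹)
    2 X ⇌ X2, settled at all times (80.70 L mol⁻¹)

In the winter run XE gave L and X while E was there, and L went on to Qa from the first L onward, with 56.0% of the charge, or 0.0280 M of L, standing at 81 min. As an estimate for that moment, my leak constant on that L reckons a loss of 2.40 × 10⁻⁴ M min⁻¹, and the E that my first-order rule leaves reckons a supply of 1.42 × 10⁻⁴ M min⁻¹, so by this estimate c(L) in the winter run is falling at 81 min, the reckoned loss being larger than the reckoned supply by 9.83 × 10⁻⁵ M min⁻¹.

The readings stem from a simulated flask for substances that don't exist, and the scatter is random.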